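The route rests on cutting the sp2–sp2 single bond of the (Z)-diene, between the cis CH= carbon and the C(=CH2) carbon. The feature exploited is the five-atom array O–CH–CH2–CH=CH that links the carbinol oxygen to that cis-alkenyl carbon. One boron atom closes it to a temporary six-membered 5,6-dihydro-1,2-oxaborinine ring, in which only the Z alkene can exist. This ring comes in one step from an α-quaternary thiazolyl aldehyde by catalytic asymmetric allylboration with an allylic gem-diboronate. The key step, a ring-opening Suzuki–Miyaura coupling with a 2-iodoalkenyl carbamate, joins both halves, delivers the Z-diene and frees the alcohol. No protecting group is used.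

Key step: step 9

Assumption 1: the sense of induction of (R)-TRIP is taken from the accepted model for allyl pinacolboronates (Re-face attack, which gives R here). The (S)-acid is equally available if the gem-diboronate responds in the opposite sense.
Assumption 2: compounds 1, 3, 5, 6, 10, 11, 12 and 18 are taken as purchasable.

Step 1
Reactants: 1 ethyl 2-cyano-2-methylpropanoate
Product: 2 ethyl 3-amino-2,2-dimethyl-3-thioxopropanoate
Conditions: (EtO)2P(S)SH (1.5 equiv), H2O, THF, 70 °C
Reagents that add atoms: O,O-diethyl dithiophosphoric acid, CCOP(=S)(S)OCC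
Why: Thiolysis of a nitrile: the dithiophosphoric acid adds across the C≡N bond, which the geminal ester makes electrophilic, and water cleaves the S–P bond of the adduct to leave the primary thioamide, while the hindered ester stays intact.

Step 2
Reactants: 2 ethyl 3-amino-2,2-dimethyl-3-thioxopropanoate, 3 1,3-dichloroacetone
Product: 4 ethyl 2-[4-(chloromethyl)-1,3-thiazol-2-yl]-2-methylpropanoate
Conditions: acetone, reflux; aq NaHCO3 work-up
Reagents that add atoms: none
Why: Hantzsch thiazole synthesis: sulfur displaces one chloride, nitrogen condenses with the ketone and loss of water aromatises the ring, so the symmetric dihaloketone necessarily leaves its second CH2Cl arm at C4.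

Step 3
Reactants: 5 pent-1-en-4-yne, 6 zirconocene hydrochloride Cp2Zr(H)Cl, 4 ethyl 2-[4-(chloromethyl)-1,3-thiazol-2-yl]-2-methylpropanoate
Product: 8 ethyl 2-{4-[(2E)-hexa-2,5-dien-1-yl]-1,3-thiazol-2-yl}-2-methylpropanoate, via alkenylzirconocene chloride 7 (not isolated)
Conditions: 5 (slight excess) + 6, THF, rt, dark; then 4, NiCl2(PPh3)2/n-BuLi (5 mol % Ni(0)), THF, rt
Reagents that add atoms: none
Why: syn-Hydrozirconation is much faster at the terminal alkyne than at the terminal alkene and places zirconium at the chain end, which fixes the E geometry, and the alkenylzirconocene then couples with retention with the benzylic-type chloride in a Ni(0)-catalysed Negishi-type alkenyl–benzyl cross-coupling, a reaction type known for chloromethylated heteroarenes.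

Step 4
Reactants: 8 ethyl 2-{4-[(2E)-hexa-2,5-dien-1-yl]-1,3-thiazol-2-yl}-2-methylpropanoate
Product: 9 2-{4-[(2E)-hexa-2,5-dien-1-yl]-1,3-thiazol-2-yl}-2-methylpropanal
Conditions: DIBAL-H (1.2 equiv), CH2Cl2, −78 °C; MeOH, aq Rochelle salt
Reagents that add atoms: none
Why: Partial ester reduction with DIBAL-H: the neopentyl-type tetrahedral aluminium hemiacetal, further held by the thiazole nitrogen, should persist at −78 °C until the quench, and the aldehyde formed has no α-hydrogen and cannot enolise.

Step 5
Reactants: 10 allyl chloride, 11 bis(pinacolato)diboron, 12 lithium diisopropylamide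
Product: 15 2,2'-(prop-2-ene-1,1-diyl)bis(4,4,5,5-tetramethyl-1,3,2-dioxaborolane), via 1-chloroallyllithium 13 (not isolated), via chloroallyl diboron ate complex 14 (not isolated)
Conditions: 12 (1.05 equiv) added to 10 + 11, THF, −95 °C, then to rt
Reagents that add atoms: none
Why: gem-Diborylation of a lithium carbenoid: LDA deprotonates allyl chloride in the presence of the diboron, the 1-chloroallyllithium is trapped at its α-carbon, and a Matteson-type 1,2-shift of the boryl group in the ate complex expels chloride.

Step 6
Reactants: 9 2-{4-[(2E)-hexa-2,5-dien-1-yl]-1,3-thiazol-2-yl}-2-methylpropanal, 15 2,2'-(prop-2-ene-1,1-diyl)bis(4,4,5,5-tetramethyl-1,3,2-dioxaborolane)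
Product: 17 (6R)-6-(2-{4-[(2E)-hexa-2,5-dien-1-yl]-1,3-thiazol-2-yl}propan-2-yl)-5,6-dihydro-2H-1,2-oxaborinin-2-ol, via O-boryl (Z)-alkenylboronate 16 (not isolated)
Conditions: (R)-TRIP (10 mol %), 4 Å MS, toluene, −20 °C to rt; then THF–H2O, SiO2
Reagents that add atoms: water, O
Why: Chiral-phosphoric-acid-catalysed asymmetric allylboration through a closed chair transition state: the spectator Bpin group takes the pseudo-axial position to avoid the pinacol of the reacting boron, which sets the Z alkene, the (R)-acid bound to a boronate oxygen and to the formyl hydrogen should expose the Re face of 9, which sets the R carbinol centre, and on hydrolysis only the Z isomer can close to the six-membered B–O ring, a reaction type known for allylic gem-diboronates.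

Step 7
Reactants: 18 but-3-yn-1-amine
Product: 19 methyl but-3-yn-1-ylcarbamate
Conditions: ClCO2Me, NaHCO3, THF–H2O, 0 °C to rt
Reagents that add atoms: methyl chloroformate, COC(=O)Cl
Why: Schotten–Baumann-type N-acylation of a primary amine with a chloroformate, to which the terminal alkyne is inert.

Step 8
Reactants: 19 methyl but-3-yn-1-ylcarbamate
Product: 20 methyl (3-iodobut-3-en-1-yl)carbamate
Conditions: NaI, TMSCl, H2O (0.5 equiv), MeCN, rt
Reagents that add atoms: sodium iodide, [Na+].[I-]
Why: Markovnikov hydroiodination of a terminal alkyne with HI made in situ: protonation at the terminal carbon puts the positive charge on the internal carbon, where iodide adds, and the methyl carbamate should tolerate the short exposure at room temperature.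

Step 9
Reactants: 17 (6R)-6-(2-{4-[(2E)-hexa-2,5-dien-1-yl]-1,3-thiazol-2-yl}propan-2-yl)-5,6-dihydro-2H-1,2-oxaborinin-2-ol, 20 methyl (3-iodobut-3-en-1-yl)carbamate
Product: 21 methyl N-[(4Z,7R)-8-{4-[(2E)-hexa-2,5-dien-1-yl]-1,3-thiazol-2-yl}-7-hydroxy-8-methyl-3-methylidenenon-4-en-1-yl]carbamate
Conditions: PdCl2(dppf)·CH2Cl2 (5 mol %), K3PO4 (3 equiv), degassed THF–H2O, rt, dark
Reagents that add atoms: none
Why: Pd(0) inserts into the C–I bond of 20, the hydroxyboronate form of 17 transfers its alkenyl carbon to palladium through a Pd–O–B bridge, and reductive elimination forms the C(sp2)–C(sp2) bond, each event with retention at both alkenyl carbons. The closest known reaction type is the Suzuki–Miyaura coupling of cyclic alkenylboronic half-esters (1,2-oxaborin-3-enes) with alkenyl and aryl halides. No ring is closed: the six-membered B–O ring is opened, and hydrolysis of the remaining B–O bond frees the carbinol OH in the same operation. No new stereocentre is made, since the R carbinol centre is a spectator and the Z geometry stored in the endocyclic C=C of 17 is carried over by retention. The step needs chemoselectivity for the alkenyl iodide over the thiazole, the skipped diene and the free NH and OH groups, which the fast oxidative addition of a C(sp2)–I bond at room temperature secures. It also needs suppression of Z-to-E drift, protodeboronation and thermal 1,5-hydrogen shift of the product, for which a bidentate ligand, a mild phosphate base and ambient temperature are chosen.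

Compound list
1 | ethyl 2-cyano-2-methylpropanoate | CCOC(=O)C(C)(C)C#N | starting material
2 | ethyl 3-amino-2,2-dimethyl-3-thioxopropanoate | CCOC(=O)C(C)(C)C(N)=S | intermediate
3 | 1,3-dichloroacetone | ClCC(=O)CCl | starting material
4 | ethyl 2-[4-(chloromethyl)-1,3-thiazol-2-yl]-2-methylpropanoate | CCOC(=O)C(C)(C)c1nc(CCl)cs1 | intermediate
5 | pent-1-en-4-yne | C=CCC#C | starting material
6 | zirconocene hydrochloride, Cp2Zr(H)Cl | [H][Zr](Cl)(C1C=CC=C1)C1C=CC=C1 | starting material
7 | chloro[(1E)-penta-1,4-dien-1-yl]zirconocene | C=CC/C=C/[Zr](Cl)(C1C=CC=C1)C1C=CC=C1 | intermediate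
8 | ethyl 2-{4-[(2E)-hexa-2,5-dien-1-yl]-1,3-thiazol-2-yl}-2-methylpropanoate | CCOC(=O)C(C)(C)c1nc(C/C=C/CC=C)cs1 | intermediate
9 | 2-{4-[(2E)-hexa-2,5-dien-1-yl]-1,3-thiazol-2-yl}-2-methylpropanal | O=CC(C)(C)c1nc(C/C=C/CC=C)cs1 | intermediate
10 | allyl chloride | C=CCCl | starting material
11 | bis(pinacolato)diboron | CC1(C)OB(OC1(C)C)B1OC(C)(C)C(C)(C)O1 | starting material
12 | lithium diisopropylamide | [Li+].CC(C)[N-]C(C)C | starting material
13 | 1-chloroallyllithium | [Li]C(Cl)C=C | intermediate
14 | lithium (1-chloroallyl)diboron ate complex | [Li+].C=CC(Cl)[B-]1(OC(C)(C)C(C)(C)O1)B1OC(C)(C)C(C)(C)O1 | intermediate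
15 | 2,2'-(prop-2-ene-1,1-diyl)bis(4,4,5,5-tetramethyl-1,3,2-dioxaborolane) | C=CC(B1OC(C)(C)C(C)(C)O1)B1OC(C)(C)C(C)(C)O1 | intermediate
16 | pinacol borate of (3R,5Z)-2-{4-[(2E)-hexa-2,5-dien-1-yl]-1,3-thiazol-2-yl}-2-methyl-6-(pinacolboryl)hex-5-en-3-ol | C=CC/C=C/Cc1csc(C(C)(C)[C@H](OB2OC(C)(C)C(C)(C)O2)C/C=C\B2OC(C)(C)C(C)(C)O2)n1 | intermediate
17 | (6R)-6-(2-{4-[(2E)-hexa-2,5-dien-1-yl]-1,3-thiazol-2-yl}propan-2-yl)-5,6-dihydro-2H-1,2-oxaborinin-2-ol | C=CC/C=C/Cc1csc(C(C)(C)[C@H]2CC=CB(O)O2)n1 | intermediate
18 | but-3-yn-1-amine | C#CCCN | starting material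
19 | methyl but-3-yn-1-ylcarbamate | C#CCCNC(=O)OC | intermediate
20 | methyl (3-iodobut-3-en-1-yl)carbamate | C=C(I)CCNC(=O)OC | intermediate
21 | methyl N-[(4Z,7R)-8-{4-[(2E)-hexa-2,5-dien-1-yl]-1,3-thiazol-2-yl}-7-hydroxy-8-methyl-3-methylidenenon-4-en-1-yl]carbamate, (R)-carbinol, (Z)-diene, (E)-skipped diene | C=CC/C=C/Cc1csc(C(C)(C)[C@H](O)C/C=C\C(=C)CCNC(=O)OC)n1 | target

Total step count: 9
Longest linear sequence: 6 steps (steps 1, 2, 3, 4, 6, 9)

Steps most likely to fail

Step 6. The addition may be sluggish and the facial or Z/E selectivity poor, because the formyl group is neopentyl-like and the thiazole nitrogen can tie up the acid catalyst. The fallback sets out from 9 and comes back at 17. It moves stereocontrol from a catalyst to a stoichiometric chiral reagent and brings in the boron afterwards. Asymmetric propargylation of 9 uses a chiral allenylborane carrying the bis-sulfonamide of 1,2-diphenylethane-1,2-diamine on boron, in the enantiomer that attacks the Re face. It should give the homopropargylic alcohol (3R)-2-{4-[(2E)-hexa-2,5-dien-1-yl]-1,3-thiazol-2-yl}-2-methylhex-5-yn-3-ol F1. Its terminal alkyne then undergoes formal trans-hydroboration with pinacolborane by way of a rhodium vinylidene ([Rh(cod)Cl]2, P(iPr)3, Et3N), a path open only to a terminal alkyne. This should give the (Z)-alkenylboronate (3R,5Z)-2-{4-[(2E)-hexa-2,5-dien-1-yl]-1,3-thiazol-2-yl}-2-methyl-6-(4,4,5,5-tetramethyl-1,3,2-dioxaborolan-2-yl)hex-5-en-3-ol F2, which closes to 17 on aqueous work-up.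

Step 9. The half-ester may protodeboronate in basic aqueous medium, the Z geometry may drift at palladium, or thiazole coordination may slow the catalyst. The fallback sets out from 17 and 20 and comes back at 21. It reverses the polarity of both partners and removes the base.
- Iododeboronation of 17 with NIS (MeCN, 0 °C, dark), which goes with retention, should give the alkenyl iodide (3R,5Z)-2-{4-[(2E)-hexa-2,5-dien-1-yl]-1,3-thiazol-2-yl}-6-iodo-2-methylhex-5-en-3-ol F3.
- Palladium-catalysed stannylation of 20 with hexabutylditin should give the alkenylstannane methyl [3-(tributylstannyl)but-3-en-1-yl]carbamate F4.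
- A neutral Stille coupling of the two (Pd2(dba)3, AsPh3, CuI, DMF, rt) should give 21.

Step 3. Hydrozirconation of the volatile enyne may discriminate incompletely between alkyne and alkene, or metal hydrides may move the skipped diene into conjugation. The fallback sets out from 4 and comes back at 8. It assembles the 1,4-diene at its other sp3–sp2 bond.
- Stille coupling of 4 with purchased (E)-3-(tributylstannyl)prop-2-en-1-ol should give the allylic alcohol ethyl 2-{4-[(2E)-4-hydroxybut-2-en-1-yl]-1,3-thiazol-2-yl}-2-methylpropanoate F5.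
- Acetylation (Ac2O, pyridine) should give the allylic acetate ethyl 2-{4-[(2E)-4-acetoxybut-2-en-1-yl]-1,3-thiazol-2-yl}-2-methylpropanoate F6.
- A Pd(0)-catalysed allyl–vinyl Stille coupling with tributyl(vinyl)stannane (Pd(dba)2, LiCl, DMF) forms the bond at the less hindered terminus of the π-allyl and should give 8 with the E alkene.

Further compounds
F1 | step 6 | (3R)-2-{4-[(2E)-hexa-2,5-dien-1-yl]-1,3-thiazol-2-yl}-2-methylhex-5-yn-3-ol | C=CC/C=C/Cc1csc(C(C)(C)[C@H](O)CC#C)n1
F2 | step 6 | (3R,5Z)-2-{4-[(2E)-hexa-2,5-dien-1-yl]-1,3-thiazol-2-yl}-2-methyl-6-(4,4,5,5-tetramethyl-1,3,2-dioxaborolan-2-yl)hex-5-en-3-ol | C=CC/C=C/Cc1csc(C(C)(C)[C@H](O)C/C=C\B2OC(C)(C)C(C)(C)O2)n1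
F3 | step 9 | (3R,5Z)-2-{4-[(2E)-hexa-2,5-dien-1-yl]-1,3-thiazol-2-yl}-6-iodo-2-methylhex-5-en-3-ol | C=CC/C=C/Cc1csc(C(C)(C)[C@H](O)C/C=C\I)n1
F4 | step 9 | methyl [3-(tributylstannyl)but-3-en-1-yl]carbamate | C=C(CCNC(=O)OC)[Sn](CCCC)(CCCC)CCCC
F5 | step 3 | ethyl 2-{4-[(2E)-4-hydroxybut-2-en-1-yl]-1,3-thiazol-2-yl}-2-methylpropanoate | CCOC(=O)C(C)(C)c1nc(C/C=C/CO)cs1
F6 | step 3 | ethyl 2-{4-[(2E)-4-acetoxybut-2-en-1-yl]-1,3-thiazol-2-yl}-2-methylpropanoate | CCOC(=O)C(C)(C)c1nc(C/C=C/COC(C)=O)cs1
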